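**Retrosynthetic overview**
1. Gentiside D (13) is the aromatic tautomer of ene-dione 12, which should arise by double oxidation of cyclohexene diol 11. The benzene ring, the only ring, is therefore built as a cyclohexene and aromatised last.
2. The strategy rests on the ring bond C4–C5, which lies opposite the contiguous triad C1 (ester), C2 (OH), C3 (OH). A retro-metathesis cut of C4=C5 opens the ring to acyclic diene 9, which already carries the ester, O2 and O3 in the right order.
3. Diene 9 comes from an aldol reaction forming the C1–C2 bond between the lithium enolate of pent-4-enoate 3 (supplies C1, C6, C5) and 2-silyloxybut-3-enal 7 (supplies C2, C3, C4).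
4. Ester 3 comes from acid chloride 1 and alcohol 2; aldehyde 7 comes from but-3-ene-1,2-diol 4 by silylation, selective primary desilylation and oxidation.
5. O3 stays silylated until the ring exists, because a free O3–H in the open chain sits gamma to the ester carbonyl and would lactonise with loss of 2. One ring is closed in step 6 and aromatised in step 8.

Key step: step 6

Assumption: 16-methylheptadecan-1-ol (2) is bought as the single iso-branched isomer and but-3-ene-1,2-diol (4) as the racemate; the target has no stereocentre, so all intermediates are carried as racemates or diastereomer mixtures.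

**Step 1**
Reactants: 1 pent-4-enoyl chloride; 2 16-methylheptadecan-1-ol
Product: 3 16-methylheptadecyl pent-4-enoate
Conditions: Et3N, DMAP (cat.), CH2Cl2, 0 °C → rt
Reagents that add atoms: none
Why: DMAP-catalysed acylation of a primary alcohol by an acid chloride (nucleophilic acyl substitution) is dependable and leaves the terminal alkene untouched.

**Step 2**
Reactants: 4 but-3-ene-1,2-diol (racemic)
Product: 5 3,4-bis[(tert-butyldimethylsilyl)oxy]but-1-ene (racemic)
Conditions: TBSCl (2.4 equiv), imidazole, DMF, rt
Reagents that add atoms: tert-butyldimethylsilyl chloride (TBSCl), CC(C)(C)[Si](C)(C)Cl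
Why: Imidazole-promoted silylation in DMF with excess silyl chloride should cap both the primary and the allylic secondary hydroxyl.

**Step 3**
Reactants: 5 3,4-bis[(tert-butyldimethylsilyl)oxy]but-1-ene
Product: 6 2-[(tert-butyldimethylsilyl)oxy]but-3-en-1-ol (racemic)
Conditions: HF·pyridine, pyridine, THF, 0 °C
Reagents that add atoms: none
Why: Selective fluoride-mediated desilylation should cleave the unhindered primary silyl ether well before the secondary allylic one, and the buffered acidic medium gives no alkoxide that could shift the remaining silyl group from O2 to O1.

**Step 4**
Reactants: 6 2-[(tert-butyldimethylsilyl)oxy]but-3-en-1-ol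
Product: 7 2-[(tert-butyldimethylsilyl)oxy]but-3-enal (racemic, used crude at once)
Conditions: Dess–Martin periodinane, pyridine, CH2Cl2, 0 °C
Reagents that add atoms: none
Why: Dess–Martin oxidation under pyridine buffering is near neutral and fast, so the alpha-silyloxy beta,gamma-unsaturated aldehyde should form without the double bond moving into conjugation.

**Step 5**
Reactants: 3 16-methylheptadecyl pent-4-enoate; 7 2-[(tert-butyldimethylsilyl)oxy]but-3-enal
Product: 9 16-methylheptadecyl 4-[(tert-butyldimethylsilyl)oxy]-3-hydroxy-2-(prop-2-en-1-yl)hex-5-enoate (mixture of diastereomers), via lithium ester enolate 8 (not isolated)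
Conditions: LDA (LiN(iPr)2), THF, −78 °C; then 7, −78 °C; AcOH, −78 °C
Reagents that add atoms: none
Why: Directed aldol addition of the kinetic lithium ester enolate to the electrophilic alpha-silyloxy aldehyde should be faster than proton transfer at −78 °C, the cold acetic acid quench forestalls retro-aldol and silyl migration, and the two new stereocentres are set without control because all are erased in step 8.

**Step 6**
Reactants: 9 16-methylheptadecyl 4-[(tert-butyldimethylsilyl)oxy]-3-hydroxy-2-(prop-2-en-1-yl)hex-5-enoate
Product: 10 16-methylheptadecyl 3-[(tert-butyldimethylsilyl)oxy]-2-hydroxycyclohex-4-ene-1-carboxylate (mixture of diastereomers)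
Conditions: second-generation Grubbs catalyst (H2IMes)(PCy3)Cl2Ru=CHPh (5 mol %), CH2Cl2 (0.005 M), 40 °C
Reagents that add atoms: none
Why: Ring-closing olefin metathesis: the ruthenium benzylidene exchanges onto the unhindered allyl terminus (C5), the new alkylidene adds [2+2] across the vinyl group on the silyloxy carbon (C4), and cycloreversion of the ruthenacyclobutane releases the C4=C5 double bond and Ru=CH2, which carries the chain with loss of ethylene. The closest known reaction type is the metathesis closure of oxygenated 1,7-dienes to cyclohexenes, as practised for carbasugar-type rings. The six-membered carbocycle is closed by joining the two internal alkene CH carbons, both terminal CH2 groups leaving as ethylene. No stereocentre is formed; the three existing ones are carried as a mixture, every diastereomer can reach the strain-free half-chair, and all are erased in step 8. The selectivity needed is ring closure over acyclic diene oligomerisation and over ruthenium hydride migration of the allyl double bond, which high dilution, the ease of six-ring formation from two monosubstituted alkenes and the irreversible escape of ethylene should secure. The free C2 hydroxyl and the ester are inert to the catalyst, and the silyl ether at C3 only slows the second cycloaddition, which the N-heterocyclic carbene catalyst tolerates.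

**Step 7**
Reactants: 10 16-methylheptadecyl 3-[(tert-butyldimethylsilyl)oxy]-2-hydroxycyclohex-4-ene-1-carboxylate
Product: 11 16-methylheptadecyl 2,3-dihydroxycyclohex-4-ene-1-carboxylate (mixture of diastereomers)
Conditions: HF (48% aq), MeCN, 0 °C → rt
Reagents that add atoms: none
Why: Fluoride-driven cleavage of the secondary silyl ether under mildly acidic conditions spares the ester and the beta-hydroxy ester, and with the ring in place the C3 hydroxyl and the ester could only lactonise through a bridged bicycle, so the alcohol 2 unit should stay attached.

**Step 8**
Reactants: 11 16-methylheptadecyl 2,3-dihydroxycyclohex-4-ene-1-carboxylate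
Product: 13 gentiside D (16-methylheptadecyl 2,3-dihydroxybenzoate), via ene-dione 12 (not isolated)
Conditions: DMSO, (CF3CO)2O, CH2Cl2, −78 °C; Et3N, −78 °C → rt
Reagents that add atoms: none
Why: Swern-type oxidation with anhydride-activated DMSO, a known way to take vicinal diols to 1,2-diones without C–C cleavage, should convert both carbinols to alkoxysulfonium salts before Et3N collapses them to ene-dione 12, which is the keto tautomer of the catechol and should aromatise under the same base by enolisation of the beta-keto ester and vinylogous enolisation through C6–H, erasing every stereocentre.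

**Compound list**
1 | pent-4-enoyl chloride | C=CCCC(=O)Cl | starting material
2 | 16-methylheptadecan-1-ol | CC(C)CCCCCCCCCCCCCCCO | starting material
3 | 16-methylheptadecyl pent-4-enoate | CC(C)CCCCCCCCCCCCCCCOC(=O)CCC=C | intermediate
4 | but-3-ene-1,2-diol (racemic) | C=CC(O)CO | starting material
5 | 3,4-bis[(tert-butyldimethylsilyl)oxy]but-1-ene (racemic) | C=CC(O[Si](C)(C)C(C)(C)C)CO[Si](C)(C)C(C)(C)C | intermediate
6 | 2-[(tert-butyldimethylsilyl)oxy]but-3-en-1-ol (racemic) | C=CC(O[Si](C)(C)C(C)(C)C)CO | intermediate
7 | 2-[(tert-butyldimethylsilyl)oxy]but-3-enal (racemic) | C=CC(O[Si](C)(C)C(C)(C)C)C=O | intermediate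
8 | lithium 1-(16-methylheptadecyloxy)penta-1,4-dien-1-olate (lithium enolate of 3, geometry immaterial, not isolated) | [Li+].CC(C)CCCCCCCCCCCCCCCOC([O-])=CCC=C | intermediate
9 | 16-methylheptadecyl 4-[(tert-butyldimethylsilyl)oxy]-3-hydroxy-2-(prop-2-en-1-yl)hex-5-enoate (mixture of diastereomers) | CC(C)CCCCCCCCCCCCCCCOC(=O)C(CC=C)C(O)C(O[Si](C)(C)C(C)(C)C)C=C | intermediate
10 | 16-methylheptadecyl 3-[(tert-butyldimethylsilyl)oxy]-2-hydroxycyclohex-4-ene-1-carboxylate (mixture of diastereomers) | CC(C)CCCCCCCCCCCCCCCOC(=O)C1CC=CC(O[Si](C)(C)C(C)(C)C)C1O | intermediate
11 | 16-methylheptadecyl 2,3-dihydroxycyclohex-4-ene-1-carboxylate (mixture of diastereomers) | CC(C)CCCCCCCCCCCCCCCOC(=O)C1CC=CC(O)C1O | intermediate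
12 | 16-methylheptadecyl 2,3-dioxocyclohex-4-ene-1-carboxylate (racemic, not isolated) | CC(C)CCCCCCCCCCCCCCCOC(=O)C1CC=CC(=O)C1=O | intermediate
13 | gentiside D, 16-methylheptadecyl 2,3-dihydroxybenzoate (no stereocentre) | CC(C)CCCCCCCCCCCCCCCOC(=O)c1cccc(O)c1O | target

**Step count**
Total steps: 8. Longest linear sequence: 7 steps (4 → 13, steps 2 to 8).

**Steps most likely to fail**

Step 8 (double oxidation and aromatisation). Three processes threaten it. The activated oxygen at C2 lies beta to the ester and may be lost by elimination instead of being oxidised, which would lead towards a 3-hydroxybenzoate. The oxidation may stall at the alpha-ketol stage. The freed catechol may be methylthiomethylated by surplus activated DMSO. The fallback sets out from 11 and replaces sulfonium chemistry by hypervalent iodine with deliberate over-oxidation. IBX (excess) in DMSO at rt oxidises vicinal diols to 1,2-diones without glycol cleavage and puts no leaving group on C2. Any catechol that aromatises in the pot is expected to go on to the ortho-quinone 16-methylheptadecyl 5,6-dioxocyclohexa-1,3-diene-1-carboxylate F1. The whole mixture is then reduced with aqueous Na2S2O4 in the work-up, which returns the route at 13.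

Step 5 (aldol). The alpha-hydrogen of 7 is activated by the formyl group, the vinyl group and the silyloxy group. Proton transfer to the basic ester enolate would return 3 and move the aldehyde double bond into conjugation. Retro-aldol or oxygen-to-oxygen silyl migration in the lithium aldolate is a further loss pathway. The fallback sets out from 3 and avoids a basic enolate altogether. The ester is converted (LDA (LiN(iPr)2), Me3SiCl, THF, −78 °C, non-aqueous work-up) into its silyl ketene acetal [1-(16-methylheptadecyloxy)penta-1,4-dien-1-yl]oxytrimethylsilane F2. This neutral nucleophile is combined with 7 in a Mukaiyama aldol addition under BF3·OEt2 in CH2Cl2 at −78 °C. Aqueous NaHCO3 work-up returns the route at 9.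

Step 6 (ring-closing metathesis, key step). The second cycloaddition at the vinyl group next to the bulky silyl ether may be slow. That would give time for intermolecular metathesis to oligomers and for hydride-mediated migration of the allyl double bond, which leads to ring-contracted material. The fallback sets out from 9 and changes the substrate to one in which the allylic oxygen assists the catalyst. The silyl group is removed first (HF 48% aq, MeCN, 0 °C) to give 16-methylheptadecyl 3,4-dihydroxy-2-(prop-2-en-1-yl)hex-5-enoate F3, which is kept cold and used at once to limit gamma-lactonisation. It is closed with the phosphine-free Hoveyda–Grubbs second-generation catalyst (H2IMes)Cl2Ru=CH(C6H4-2-OiPr) in dilute CH2Cl2 at 40 °C with 1,4-benzoquinone as hydride scavenger. The free allylic hydroxyl is known to speed up metathesis at its vinyl group. This returns the route at 11 and makes step 7 unnecessary.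

**Further compounds**
F1 | step 8 | 16-methylheptadecyl 5,6-dioxocyclohexa-1,3-diene-1-carboxylate | CC(C)CCCCCCCCCCCCCCCOC(=O)C1=CC=CC(=O)C1=O
F2 | step 5 | [1-(16-methylheptadecyloxy)penta-1,4-dien-1-yl]oxytrimethylsilane | CC(C)CCCCCCCCCCCCCCCOC(O[Si](C)(C)C)=CCC=C
F3 | step 6 | 16-methylheptadecyl 3,4-dihydroxy-2-(prop-2-en-1-yl)hex-5-enoate (mixture of diastereomers) | CC(C)CCCCCCCCCCCCCCCOC(=O)C(CC=C)C(O)C(O)C=C
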